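The isoflavone is disconnected through ring A: the bonds C4a–C5, C5–C6 and C7–C8 are made last, on a preformed ring C that already carries ring B. One photochemical benzannulation of a 2-(diazoacetyl)-5-aryl-4-pyranone with (triisopropylsiloxy)acetylene builds the carbocycle C4a/C5/C6/C7/C8/C8a. It exploits the meta-dioxygenated ring A: the ketene carbon becomes C5 with its free hydroxyl next to the C4 carbonyl, the alkyne carbon becomes C7 as a silyl ether. The precursor joins kojic acid (ring C, via its 5-triflate) to a ring-B pinacol boronate from 2-bromoisovanillin that bears two benzyl ethers and a triethylsilyl-protected tertiary alcohol.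

Key step: step 13

Remark: the target has no stereocentre and is achiral, so no step has to control configuration.
Remark: (triisopropylsiloxy)acetylene is not assumed to be purchasable and is made in step 12 from acetylene.
Abbreviation used in names: Ar = 2,4-bis(benzyloxy)-5-methoxy-3-[3-methyl-3-(triethylsilyloxy)butyl]phenyl.

Step 1
Reactants: 1 2-methylbut-3-en-2-ol
Product: 2 triethyl[(2-methylbut-3-en-2-yl)oxy]silane
Conditions: TESOTf, 2,6-lutidine, CH2Cl2, 0 °C
Reagents that add atoms: triethylsilyl trifluoromethanesulfonate, CC[Si](CC)(CC)OS(=O)(=O)C(F)(F)F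
Why: O-silylation of a tertiary alcohol with a silyl triflate and a hindered pyridine base is general, and the triethylsilyl ether later shields this hydroxyl from the acid chloride and the ketene while staying cleavable by fluoride.

Step 2
Reactants: 3 2-bromo-3-hydroxy-4-methoxybenzaldehyde (2-bromoisovanillin)
Product: 4 3-(benzyloxy)-2-bromo-4-methoxybenzaldehyde
Conditions: BnBr, K2CO3, DMF, rt
Reagents that add atoms: benzyl bromide, BrCc1ccccc1
Why: Williamson etherification of the acidic phenol installs a group that should survive every later step and leaves at the end by neutral hydrogenolysis.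

Step 3
Reactants: 4 3-(benzyloxy)-2-bromo-4-methoxybenzaldehyde
Product: 6 3-(benzyloxy)-2-bromo-4-methoxyphenol, via aryl formate 5 (not isolated)
Conditions: mCPBA, CH2Cl2, rt; then K2CO3 (cat.), MeOH, rt
Reagents that add atoms: 3-chloroperoxybenzoic acid, OOC(=O)c1cccc(Cl)c1
Why: Baeyer–Villiger (Dakin-type) oxidation in which the electron-rich aryl group, activated by the para methoxy group, migrates in preference to hydrogen, followed by methanolysis of the formate to unveil the future 2'-oxygen.

Step 4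
Reactants: 6 3-(benzyloxy)-2-bromo-4-methoxyphenol
Product: 7 1,3-bis(benzyloxy)-2-bromo-4-methoxybenzene
Conditions: BnBr, K2CO3, DMF, 50 °C
Reagents that add atoms: benzyl bromide, BrCc1ccccc1
Why: Williamson etherification of the new phenol gives both ring-B oxygens the same hydrogenolysable protecting group.

Step 5
Reactants: 2 triethyl[(2-methylbut-3-en-2-yl)oxy]silane; 7 1,3-bis(benzyloxy)-2-bromo-4-methoxybenzene
Product: 9 {[4-(2,6-bis(benzyloxy)-3-methoxyphenyl)-2-methylbutan-2-yl]oxy}triethylsilane, via alkyl-9-BBN borane 8 (not isolated)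
Conditions: 2, 9-BBN-H, THF, rt; then 7, Pd(OAc)2 (cat.), SPhos (cat.), aq. K3PO4, THF, 65 °C
Reagents that add atoms: none
Why: Anti-Markovnikov hydroboration of the terminal alkene with 9-BBN followed by B-alkyl Suzuki–Miyaura coupling, with a bulky dialkylbiarylphosphine ligand chosen to promote oxidative addition into the doubly ortho-alkoxylated bromide.

Step 6
Reactants: 9 {[4-(2,6-bis(benzyloxy)-3-methoxyphenyl)-2-methylbutan-2-yl]oxy}triethylsilane
Product: 10 {[4-(2,6-bis(benzyloxy)-3-bromo-5-methoxyphenyl)-2-methylbutan-2-yl]oxy}triethylsilane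
Conditions: NBS, MeCN, 0 °C to rt, dark
Reagents that add atoms: N-bromosuccinimide, BrN1C(=O)CCC1=O
Why: Electrophilic aromatic bromination, which should take the free position ortho to one benzyloxy group and para to the other (the future C1') and not the position that is only ortho to the methoxy group.

Step 7
Reactants: 10 {[4-(2,6-bis(benzyloxy)-3-bromo-5-methoxyphenyl)-2-methylbutan-2-yl]oxy}triethylsilane
Product: 11 2-Ar-4,4,5,5-tetramethyl-1,3,2-dioxaborolane (ring-B pinacol boronate)
Conditions: B2pin2, Pd(dppf)Cl2 (cat.), KOAc, 1,4-dioxane, 90 °C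
Reagents that add atoms: bis(pinacolato)diboron, CC1(C)OB(OC1(C)C)B1OC(C)(C)C(C)(C)O1
Why: Miyaura borylation of the aryl bromide runs under weakly basic conditions that leave the silyl and benzyl ethers untouched.

Step 8
Reactants: 12 kojic acid (5-hydroxy-2-(hydroxymethyl)-4H-pyran-4-one)
Product: 13 6-(hydroxymethyl)-4-oxo-4H-pyran-3-yl trifluoromethanesulfonate (kojic acid 5-triflate)
Conditions: PhNTf2, Et3N, DMF, 0 °C to rt
Reagents that add atoms: N-phenylbis(trifluoromethanesulfonimide), FC(F)(F)S(=O)(=O)N(c1ccccc1)S(=O)(=O)C(F)(F)F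
Why: Selective O-sulfonylation, because the enolic 5-hydroxyl (pKa about 8) is deprotonated by the amine and triflated by the mild reagent whereas the neutral primary alcohol does not react.

Step 9
Reactants: 11 ring-B pinacol boronate; 13 kojic acid 5-triflate
Product: 14 5-Ar-2-(hydroxymethyl)-4H-pyran-4-one
Conditions: Pd(dppf)Cl2 (cat.), K3PO4, 1,4-dioxane/H2O, 70 °C
Reagents that add atoms: none
Why: Suzuki–Miyaura coupling in which the electron-poor α-oxo enol triflate adds readily to Pd(0) and the boronate carries only one ortho substituent.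

Step 10
Reactants: 14 5-Ar-2-(hydroxymethyl)-4H-pyran-4-one
Product: 15 5-Ar-4-oxo-4H-pyran-2-carboxylic acid
Conditions: TEMPO (cat.), NaOCl (cat.), NaClO2, MeCN/phosphate buffer pH 6.7, 35 °C
Reagents that add atoms: sodium chlorite, [Na+].[O-]Cl=O
Why: TEMPO-catalysed oxidation with chlorite as terminal oxidant takes the primary alcohol through the aldehyde to the acid at near-neutral pH, which spares the silyl ether and avoids chlorination of the electron-rich ring.

Step 11
Reactants: 15 5-Ar-4-oxo-4H-pyran-2-carboxylic acid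
Product: 17 5-Ar-2-(2-diazoacetyl)-4H-pyran-4-one, via acid chloride 16 (not isolated)
Conditions: 1-chloro-N,N,2-trimethylprop-1-en-1-amine, CH2Cl2, 0 °C to rt; then CH2N2 (excess), Et2O, 0 °C
Reagents that add atoms: diazomethane, C=[N+]=[N-]
Why: Neutral conversion of the acid into its chloride with an α-chloroenamine and C-acylation of diazomethane (first stage of the Arndt–Eistert sequence), a second equivalent of diazomethane taking up the hydrogen chloride.

Step 12
Reactants: 18 acetylene
Product: 21 (triisopropylsiloxy)acetylene, via lithium acetylide 19 (not isolated), via lithium ethynolate 20 (not isolated)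
Conditions: n-BuLi, THF, −78 °C; t-BuOOLi (from t-BuOOH, LiHMDS), −78 to −20 °C; TIPSOTf, −78 to 0 °C
Reagents that add atoms: tert-butyl hydroperoxide, CC(C)(C)OO; triisopropylsilyl trifluoromethanesulfonate, CC(C)[Si](C(C)C)(C(C)C)OS(=O)(=O)C(F)(F)F
Why: Oxidation of a lithium acetylide by lithium tert-butyl peroxide gives the ynolate, which the bulky silyl triflate should capture on oxygen to give the silyl ynol ether.

Step 13
Reactants: 17 5-Ar-2-(2-diazoacetyl)-4H-pyran-4-one; 21 (triisopropylsiloxy)acetylene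
Product: 25 3-Ar-5-hydroxy-7-(triisopropylsilyloxy)-4H-chromen-4-one, via pyranonyl ketene 22 (not isolated), via siloxycyclobutenone 23 (not isolated), via dienylketene 24 (not isolated)
Conditions: 21 (2 equiv), hν (medium-pressure Hg lamp, Pyrex filter), degassed ClCH2CH2Cl, rt; then 80 °C
Reagents that add atoms: none
Why: Light expels N2 from 17 and the pyranonyl group migrates (Wolff rearrangement) to give ketene 22, whose C=C adds the polarised alkyne 21 in a [2+2] cycloaddition to cyclobutenone 23; 4π-electrocyclic opening of 23 gives dienylketene 24, which closes by 6π-electrocyclisation onto pyranone C-3 and enolises to phenol 25. The closest known reaction type is the Danheiser benzannulation in its α-diazo ketone form with siloxyalkynes, which is established for alkenyl and heteroaryl diazomethyl ketones. Ring A (C4a, C5, C6, C7, C8, C8a) is closed by a thermal disrotatory 6π-electrocyclisation that forms C4a–C5 after the [2+2] step has formed C5–C6 and C7–C8, and the four-membered ring is only transient. No stereocentre remains, since the sp3 carbon of 23 is lost on ring opening and the ring-fusion carbon C4a becomes aromatic on enolisation. The step needs regioselectivity in the [2+2] addition, secured by the nucleophilic CH terminus of 21 bonding to the electrophilic ketene carbonyl carbon so that the siloxy group ends at C7 and the free hydroxyl at C5, and site selectivity in the ring closure, secured because C-3 is the only carbon neighbour of the ketene-bearing pyranone carbon (the other neighbour is the ring oxygen). Pyrex-filtered light is chosen so that the diazo ketone is excited in preference to the aryl pyranone chromophore, and the benzyl and silyl ethers should be inert under these conditions.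

Step 14
Reactants: 25 3-Ar-5-hydroxy-7-(triisopropylsilyloxy)-4H-chromen-4-one
Product: 26 3-[2,4-bis(benzyloxy)-3-(3-hydroxy-3-methylbutyl)-5-methoxyphenyl]-5,7-dihydroxy-4H-chromen-4-one
Conditions: TBAF, AcOH, THF, 0 °C to rt
Reagents that add atoms: none
Why: Fluoride-mediated cleavage of the aryl triisopropylsilyl and tertiary triethylsilyl ethers, buffered with acetic acid so that neither base nor acid can touch the chromone or the tertiary alcohol.

Step 15
Reactants: 26 3-[2,4-bis(benzyloxy)-3-(3-hydroxy-3-methylbutyl)-5-methoxyphenyl]-5,7-dihydroxy-4H-chromen-4-one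
Product: 27 3-[2,4-dihydroxy-3-(3-hydroxy-3-methylbutyl)-5-methoxyphenyl]-5,7-dihydroxy-4H-chromen-4-one (target)
Conditions: H2 (1 atm), 10% Pd/C, EtOAc/MeOH, rt
Reagents that add atoms: none
Why: Catalytic hydrogenolysis of the two benzyl ethers under neutral conditions, which avoids the acid-induced closure of the tertiary alcohol onto a neighbouring phenol to a dimethylchroman.

Compound list
1 | 2-methylbut-3-en-2-ol | C=CC(C)(C)O | starting material
2 | triethyl[(2-methylbut-3-en-2-yl)oxy]silane | C=CC(C)(C)O[Si](CC)(CC)CC | intermediate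
3 | 2-bromo-3-hydroxy-4-methoxybenzaldehyde | O=Cc1ccc(OC)c(O)c1Br | starting material
4 | 3-(benzyloxy)-2-bromo-4-methoxybenzaldehyde | O=Cc1ccc(OC)c(OCc2ccccc2)c1Br | intermediate
5 | 3-(benzyloxy)-2-bromo-4-methoxyphenyl formate | O=COc1ccc(OC)c(OCc2ccccc2)c1Br | intermediate (not isolated)
6 | 3-(benzyloxy)-2-bromo-4-methoxyphenol | Oc1ccc(OC)c(OCc2ccccc2)c1Br | intermediate
7 | 1,3-bis(benzyloxy)-2-bromo-4-methoxybenzene | COc1ccc(OCc2ccccc2)c(Br)c1OCc3ccccc3 | intermediate
8 | 9-[3-methyl-3-(triethylsilyloxy)butyl]-9-borabicyclo[3.3.1]nonane | CC[Si](CC)(CC)OC(C)(C)CCB1C2CCCC1CCC2 | intermediate (not isolated)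
9 | {[4-(2,6-bis(benzyloxy)-3-methoxyphenyl)-2-methylbutan-2-yl]oxy}triethylsilane | COc1ccc(OCc2ccccc2)c(CCC(C)(C)O[Si](CC)(CC)CC)c1OCc3ccccc3 | intermediate
10 | {[4-(2,6-bis(benzyloxy)-3-bromo-5-methoxyphenyl)-2-methylbutan-2-yl]oxy}triethylsilane | COc1cc(Br)c(OCc2ccccc2)c(CCC(C)(C)O[Si](CC)(CC)CC)c1OCc3ccccc3 | intermediate
11 | 2-{2,4-bis(benzyloxy)-5-methoxy-3-[3-methyl-3-(triethylsilyloxy)butyl]phenyl}-4,4,5,5-tetramethyl-1,3,2-dioxaborolane | CC1(C)OB(OC1(C)C)c2cc(OC)c(OCc3ccccc3)c(CCC(C)(C)O[Si](CC)(CC)CC)c2OCc4ccccc4 | intermediate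
12 | kojic acid, 5-hydroxy-2-(hydroxymethyl)-4H-pyran-4-one | O=c1cc(CO)occ1O | starting material
13 | 6-(hydroxymethyl)-4-oxo-4H-pyran-3-yl trifluoromethanesulfonate | O=c1cc(CO)occ1OS(=O)(=O)C(F)(F)F | intermediate
14 | 5-{2,4-bis(benzyloxy)-5-methoxy-3-[3-methyl-3-(triethylsilyloxy)butyl]phenyl}-2-(hydroxymethyl)-4H-pyran-4-one | O=c1cc(CO)occ1-c2cc(OC)c(OCc3ccccc3)c(CCC(C)(C)O[Si](CC)(CC)CC)c2OCc4ccccc4 | intermediate
15 | 5-{2,4-bis(benzyloxy)-5-methoxy-3-[3-methyl-3-(triethylsilyloxy)butyl]phenyl}-4-oxo-4H-pyran-2-carboxylic acid | OC(=O)c1cc(=O)c(co1)-c2cc(OC)c(OCc3ccccc3)c(CCC(C)(C)O[Si](CC)(CC)CC)c2OCc4ccccc4 | intermediate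
16 | 5-{2,4-bis(benzyloxy)-5-methoxy-3-[3-methyl-3-(triethylsilyloxy)butyl]phenyl}-4-oxo-4H-pyran-2-carbonyl chloride | ClC(=O)c1cc(=O)c(co1)-c2cc(OC)c(OCc3ccccc3)c(CCC(C)(C)O[Si](CC)(CC)CC)c2OCc4ccccc4 | intermediate (not isolated)
17 | 5-{2,4-bis(benzyloxy)-5-methoxy-3-[3-methyl-3-(triethylsilyloxy)butyl]phenyl}-2-(2-diazoacetyl)-4H-pyran-4-one | [N-]=[N+]=CC(=O)c1cc(=O)c(co1)-c2cc(OC)c(OCc3ccccc3)c(CCC(C)(C)O[Si](CC)(CC)CC)c2OCc4ccccc4 | intermediate (key-step precursor)
18 | acetylene (ethyne) | C#C | starting material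
19 | lithium acetylide (ethynyllithium) | [Li]C#C | intermediate (not isolated)
20 | lithium ethynolate | [Li+].[O-]C#C | intermediate (not isolated)
21 | (triisopropylsiloxy)acetylene, (ethynyloxy)tri(propan-2-yl)silane | C#CO[Si](C(C)C)(C(C)C)C(C)C | intermediate (key-step precursor)
22 | 2-(5-Ar-4-oxo-4H-pyran-2-yl)ethenone (pyranonyl ketene) | O=C=Cc1cc(=O)c(co1)-c2cc(OC)c(OCc3ccccc3)c(CCC(C)(C)O[Si](CC)(CC)CC)c2OCc4ccccc4 | intermediate (not isolated)
23 | 4-(5-Ar-4-oxo-4H-pyran-2-yl)-3-(triisopropylsilyloxy)cyclobut-2-en-1-one, racemic | O=C1C=C(O[Si](C(C)C)(C(C)C)C(C)C)C1c1cc(=O)c(co1)-c2cc(OC)c(OCc3ccccc3)c(CCC(C)(C)O[Si](CC)(CC)CC)c2OCc4ccccc4 | intermediate (not isolated)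
24 | (3E)-4-(5-Ar-4-oxo-4H-pyran-2-yl)-3-(triisopropylsilyloxy)buta-1,3-dien-1-one, ketene and pyranonyl cis on the C3=C4 bond | O=C=C/C(O[Si](C(C)C)(C(C)C)C(C)C)=C\c1cc(=O)c(co1)-c2cc(OC)c(OCc3ccccc3)c(CCC(C)(C)O[Si](CC)(CC)CC)c2OCc4ccccc4 | intermediate (not isolated)
25 | 3-{2,4-bis(benzyloxy)-5-methoxy-3-[3-methyl-3-(triethylsilyloxy)butyl]phenyl}-5-hydroxy-7-(triisopropylsilyloxy)-4H-chromen-4-one | O=c1c(coc2cc(O[Si](C(C)C)(C(C)C)C(C)C)cc(O)c12)-c3cc(OC)c(OCc4ccccc4)c(CCC(C)(C)O[Si](CC)(CC)CC)c3OCc5ccccc5 | intermediate (key-step product)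
26 | 3-[2,4-bis(benzyloxy)-3-(3-hydroxy-3-methylbutyl)-5-methoxyphenyl]-5,7-dihydroxy-4H-chromen-4-one | O=c1c(coc2cc(O)cc(O)c12)-c3cc(OC)c(OCc4ccccc4)c(CCC(C)(C)O)c3OCc5ccccc5 | intermediate
27 | 3-[2,4-dihydroxy-3-(3-hydroxy-3-methylbutyl)-5-methoxyphenyl]-5,7-dihydroxy-4H-chromen-4-one | COc1cc(-c2coc3cc(O)cc(O)c3c2=O)c(O)c(CCC(C)(C)O)c1O | target

Total step count: 15.
Longest linear sequence: 12 steps (steps 2 to 7, 9 to 11 and 13 to 15, from 2-bromoisovanillin 3 to target 27).

Steps most likely to fail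

Step 13. The light may also excite the aryl pyranone and cause its rearrangement. The ketene may dimerise or be trapped before it meets the alkyne. The sequence may stall at the cyclobutenone, or open to the dienylketene geometry that cannot cyclise. The fallback gives up the de novo construction of ring A and attaches a finished ring A/C unit to ring B. It sets out from boronate 11. 2,4,6-Trihydroxyacetophenone is benzylated twice (BnBr, K2CO3) to 1-[2,4-bis(benzyloxy)-6-hydroxyphenyl]ethanone F1. Condensation with DMF dimethyl acetal gives (E)-1-[2,4-bis(benzyloxy)-6-hydroxyphenyl]-3-(dimethylamino)prop-2-en-1-one F2. Iodine-induced cyclisation (I2, pyridine, CHCl3) gives 5,7-bis(benzyloxy)-3-iodo-4H-chromen-4-one F3. Suzuki coupling of F3 with 11 (Pd(dppf)Cl2, K2CO3, dioxane/H2O) should give 5,7-bis(benzyloxy)-3-Ar-4H-chromen-4-one F4. Buffered TBAF removes the triethylsilyl group to give 5,7-bis(benzyloxy)-3-[2,4-bis(benzyloxy)-3-(3-hydroxy-3-methylbutyl)-5-methoxyphenyl]-4H-chromen-4-one F5. Hydrogenolysis of the four benzyl ethers (H2, Pd/C) brings the fallback back to the route at target 27.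

Step 12. Monolithium acetylide may disproportionate before the peroxide oxidises it. The ynolate may be silylated on carbon to a silylketene. The volatile, moisture-sensitive ynol ether may be lost on isolation. The fallback replaces the silyl ynol ether by an alkyl ynol ether made through a dichlorovinyl ether, and keeps the key step. It sets out from diazo ketone 17. 2-(Trimethylsilyl)ethanol, KH and trichloroethylene give (E)-[2-(1,2-dichloroethenyloxy)ethyl]trimethylsilane F6. n-BuLi (excess) followed by methanol gives [2-(ethynyloxy)ethyl]trimethylsilane F7. Benzannulation of 17 with F7 under the conditions of step 13 should give 3-Ar-5-hydroxy-7-[2-(trimethylsilyl)ethoxy]-4H-chromen-4-one F8. TBAF in warm THF cleaves both the 2-(trimethylsilyl)ethyl ether and the triethylsilyl ether, and the fallback comes back to the route at 26.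

Step 5. Oxidative addition into the hindered, electron-rich bromide may be slow, so that protodebromination of 7 or decomposition of the alkylborane wins. The fallback makes the aryl carbon the nucleophile and builds the tertiary alcohol afterwards. It sets out from 7. Bromine–lithium exchange (n-BuLi, THF, −78 °C), transmetalation with CuBr·SMe2 and prenyl bromide give 1,3-bis(benzyloxy)-4-methoxy-2-(3-methylbut-2-en-1-yl)benzene F9. Mukaiyama hydration (Co(acac)2, PhSiH3, O2) gives the Markovnikov alcohol 4-[2,6-bis(benzyloxy)-3-methoxyphenyl]-2-methylbutan-2-ol F10. Silylation with TESOTf and 2,6-lutidine brings the fallback back to the route at 9.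

Further compounds
F1 | step 13 | 1-[2,4-bis(benzyloxy)-6-hydroxyphenyl]ethanone | CC(=O)c1c(O)cc(OCc2ccccc2)cc1OCc3ccccc3
F2 | step 13 | (E)-1-[2,4-bis(benzyloxy)-6-hydroxyphenyl]-3-(dimethylamino)prop-2-en-1-one | CN(C)/C=C/C(=O)c1c(O)cc(OCc2ccccc2)cc1OCc3ccccc3
F3 | step 13 | 5,7-bis(benzyloxy)-3-iodo-4H-chromen-4-one | O=c1c(I)coc2cc(OCc3ccccc3)cc(OCc4ccccc4)c12
F4 | step 13 | 5,7-bis(benzyloxy)-3-{2,4-bis(benzyloxy)-5-methoxy-3-[3-methyl-3-(triethylsilyloxy)butyl]phenyl}-4H-chromen-4-one | O=c1c(coc2cc(OCc3ccccc3)cc(OCc4ccccc4)c12)-c5cc(OC)c(OCc6ccccc6)c(CCC(C)(C)O[Si](CC)(CC)CC)c5OCc7ccccc7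
F5 | step 13 | 5,7-bis(benzyloxy)-3-[2,4-bis(benzyloxy)-3-(3-hydroxy-3-methylbutyl)-5-methoxyphenyl]-4H-chromen-4-one | O=c1c(coc2cc(OCc3ccccc3)cc(OCc4ccccc4)c12)-c5cc(OC)c(OCc6ccccc6)c(CCC(C)(C)O)c5OCc7ccccc7
F6 | step 12 | (E)-[2-(1,2-dichloroethenyloxy)ethyl]trimethylsilane | C[Si](C)(C)CCO/C(Cl)=C\Cl
F7 | step 12 | [2-(ethynyloxy)ethyl]trimethylsilane | C#COCC[Si](C)(C)C
F8 | step 12 | 3-{2,4-bis(benzyloxy)-5-methoxy-3-[3-methyl-3-(triethylsilyloxy)butyl]phenyl}-5-hydroxy-7-[2-(trimethylsilyl)ethoxy]-4H-chromen-4-one | O=c1c(coc2cc(OCC[Si](C)(C)C)cc(O)c12)-c3cc(OC)c(OCc4ccccc4)c(CCC(C)(C)O[Si](CC)(CC)CC)c3OCc5ccccc5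
F9 | step 5 | 1,3-bis(benzyloxy)-4-methoxy-2-(3-methylbut-2-en-1-yl)benzene | COc1ccc(OCc2ccccc2)c(CC=C(C)C)c1OCc3ccccc3
F10 | step 5 | 4-[2,6-bis(benzyloxy)-3-methoxyphenyl]-2-methylbutan-2-ol | COc1ccc(OCc2ccccc2)c(CCC(C)(C)O)c1OCc3ccccc3
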